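**Remark on the chemistry (assumptions and corrections).** The target is achiral, so no step sets or has to preserve a stereocenter. A bromoquinone entry to rings C and E would give, after reduction, a hydroquinone whose more hindered hydroxyl (C6 or E6) is the one that must be arylated. Rings C and E are therefore brought in as an ortho-bromo aldehyde, so that only the hydroxyl to be arylated is ever set free; the quinone entry is kept as a fallback. The product of Alternative 3 is correctly named a dimethyl 4,6-dihydroxy-2,5-bis(aryloxy)isophthalate. The boron aryloxides formed by BBr3 before hydrolysis are a mixture of species and are not numbered.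

## Structural features

The target is a linear heptamer of seven benzene rings (A to G) held together only by six diaryl ether oxygens. It carries eighteen free phenolic hydroxyls, has no carbon–carbon bond between rings and no stereocenter. Ring A is a 2,4,6-trihydroxyphenyl ether. Rings B, D and F are linked through para oxygens (position 1 and position 4) and carry hydroxyls at positions 3 and 5. Rings C and E are 1,2-bis(aryloxy)-3,4,5-trihydroxybenzenes with a single hydrogen at C2 (E2) next to the ether carbon C1 (E1). Ring G is a 3,4,5-trihydroxyphenyl ether. The free polyphenol, with its vicinal trihydroxy arrays on rings C, E and G, is sensitive to air and base, so the hydroxyls must stay masked until the last step. The real difficulty is making six crowded diaryl ether bonds between electron-rich rings with full regiocontrol, above all on rings C and E, where the C1 and C6 oxygens must be told apart. The key step uses the fact that the oxygens at B1, B3 and B5 lie para, ortho and ortho to B4. A formyl carbon at B4 can therefore activate three C–F bonds for substitution and afterwards be turned into the B4 hydroxyl. The same relation holds in rings D, F and G, and an ortho version of it (formyl at C6 or E6, leaving group at C1 or E1) serves rings C and E.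

## Logic of the disconnections

28 to 27. The seventeen O–CH3 bonds are cut last. Methyl ethers survive base, copper and peroxide, whereas the free polyphenol does not, so every earlier intermediate is a stable ether with exactly one reactive function. The forward step must cleave all seventeen alkyl aryl ethers, leave the six diaryl ethers alone, and deliver the product without exposure to air or base.

27 to 25 to 23 and 2. The G4 carbon–oxygen bond is traced back to a G4 formyl group, and then the O–G1, G3–O and G5–O bonds are cut. The formyl group sits para or ortho to all three, so ring G comes from 2 in two operations. The forward steps need para attack by the crowded F4 phenoxide and migration of an electron-rich aryl group to oxygen in the peroxide step.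

23 to 21 to 19 and 2. The same pair of cuts is made on ring F: the F4 hydroxyl goes back to a formyl group, then the O–F1, F3–O and F5–O bonds are cut. The demand is that the E6 phenoxide of 19, flanked by an aryloxy and a methoxy group, still reaches the para carbon of 2.

19 to 17 to 16 and 9. The E6 hydroxyl goes back to a formyl group, and the bond from the D4 oxygen to E1 is cut. The bromide of 9 stands between the formyl carbon and a ring hydrogen, so the new ether oxygen gets the hydrogen at E2 on one side and the latent hydroxyl at E6 on the other. Only one hydroxyl is ever free on ring E, so no two hydroxyls have to be differentiated. The demand is a copper-mediated C–O coupling between a di-ortho-substituted phenol and an ortho-substituted aryl bromide.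

16 to 14 to 12 and 2. Ring D is cut exactly as ring F: the D4 hydroxyl from a formyl group, then the O–D1, D3–O and D5–O bonds. The gain and the demand are the same.

12 to 10 to 6 and 9. Ring C is cut exactly as ring E: the C6 hydroxyl from a formyl group, then the bond from the B4 oxygen to C1. The same building block 9 is used twice, which halves the preparative effort for the two pentaoxygenated rings.

9 to 7. The formyl carbon–ring bond of 9 is cut. The two open positions of 7 are equivalent, each ortho to bromine and ortho/para to methoxy groups, so the formylation can give only one isomer. It must not cleave the methoxy group next to the new carbonyl.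

6 to 4 to 1 and 2. The B4 hydroxyl goes back to a formyl group, and the three carbon–oxygen bonds at B1, B3 and B5 are cut together. This is the key disconnection: the dimer arises from three commercial components in one flask. It demands para selectivity for the phenoxide of 1 and attack of methoxide on C–F in preference to the new C–OAr bond.

## Other disconnections considered

Alternative 1: The cut is the A5–A6 carbon–carbon bond, which unfolds ring A into a triketide chain. The precursor is the dimethyl 2-aryloxy-3,5-dioxoheptanedioate A2, carried on the B1 oxygen of the hexamer phenol A1 (rings B to G).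
- Forward key step: base deprotonates the terminal methylene of A2, the carbanion attacks the far ester carbonyl in a Dieckmann-type closure, and loss of methoxide with enolisation gives the benzoate A3.
- In favour: the closure mirrors polyketide folding, aromatisation drives it, and ring A arrives with its three hydroxyls free. On that point A3 is better than the chosen plan, which must cleave three more methyl ethers.
- Equal: A1 could be grown by the same iterative chemistry as here, starting from a ring B phenol protected at B1.
- Against: the chain of A2 must be attached to a crowded phenol oxygen. A triketide can also close through oxygen to a hydroxypyranone or by aldol condensation. The ester left on ring A must be removed by saponification and decarboxylation.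
- Comparison: mechanistically, a carbonyl condensation with several competing closure modes stands against an SNAr with one regiochemical question. In step economy the chosen plan is clearly ahead, because ring A costs no step at all (it is bought as 1), while the alternative spends at least four steps on it.

Alternative 2: The cut is the E6–E1 bond, which unfolds ring E into the racemic 4-hydroxy-4-(aryloxyethynyl)-2,3-dimethoxycyclobutenone A5. This would come from dimethyl squarate A4 and an aryloxyacetylide made by O-ethynylation of 16.
- Forward key step: heating A5 opens the four-membered ring to an alkynyl vinylketene. The ketene carbon bonds to the distal alkyne carbon, and hydrogen transfer within the resulting diradical gives the quinone A6 (Moore ring expansion).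
- In favour: the positions of all ring E substituents, including the hydrogen at E2, are fixed by the two components. In structural certainty it is the equal of the chosen plan. The step is neutral and needs no metal, which is better than the copper coupling of step 8.
- Against: an oxygen substituent on the alkyne terminus stabilises the radical of the competing five-membered closure, so diversion to an alkylidene cyclopentenedione is a mechanistic risk. The aryloxyalkyne costs two or three extra steps on a tetramer. A6 must still be reduced to a hydroquinone whose more hindered hydroxyl has to be arylated selectively.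
- Comparison: A6 is the same compound as F6, which the fallback reaches in one step from 16. The chosen plan needs two steps (8 and 9) for a ring E that carries a single hydroxyl, so the alternative is longer and ends at a less useful intermediate.

Alternative 3: The cut is the pair of bonds D2–D3 and D5–D6 of the central ring. The fragments are the 3-aryloxyglutaconate A7 (made from 12) and the aryloxymalonyl dichloride A8, which carries the rings E, F and G.
- Forward key step: the dienolate of A7 is acylated twice at carbon by A8, first between the fragments and then within the molecule, and enolisation gives the aromatic diester A9.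
- In favour: it is the most convergent plan, a three plus one plus three union at the centre. In convergence and in length of the longest linear sequence it is equal to or better than the chosen linear plan. The D3 and D5 hydroxyls arrive free, and the left half is an intermediate of the present route.
- Against: after the first C-acylation, a malonyl dichloride tends to acylate the enol oxygen and give a hydroxypyranone instead of a benzene ring, and A8 can lose HCl to a ketene. The right-hand trimer needs its free oxygen at E1 and therefore a separate synthesis with an extra protecting group. Two ester groups must then be removed by hydrolysis and double decarboxylation.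
- Comparison: the carbon-versus-oxygen acylation is less secure than the substitutions used here. The total step count would be clearly higher even though the longest linear sequence would be similar.

Key step: step 1

## Route

Step 1
Reactants: 1 2,4,6-trimethoxyphenol; 2 2,4,6-trifluorobenzaldehyde
Product: 4 2,6-dimethoxy-4-(2,4,6-trimethoxyphenoxy)benzaldehyde, via difluoro aldehyde 3 (not isolated)
Conditions: 2 (1.05 equiv), K2CO3, DMF, −10 °C to rt; then NaOMe (2.2 equiv), MeOH, rt to 50 °C; aqueous NH4Cl work-up
Reagents that add atoms: sodium methoxide, [Na+].[O-]C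
Why: This is a two-stage nucleophilic aromatic substitution (addition–elimination) in one flask: the potassium phenoxide of 1 adds to C4 of 2, the para formyl group takes up the negative charge of the Meisenheimer complex, and loss of fluoride gives 3. Two methoxides then replace the ortho fluorides of 3 by the same mechanism, with the charge now delocalised into the ortho formyl group. The closest known reaction type is the sequential SNAr of phenoxides and alkoxides on 2,4-difluoro- and 2,4,6-trifluorobenzaldehydes. No ring is closed and no stereocenter is formed. The step needs para selectivity in the first substitution, which should be secured by the two ortho methoxy groups of the phenoxide (they disfavour attack at a carbon flanked by the formyl group), by the dipolar aprotic solvent with a potassium counter-ion (no carbonyl-directed ortho delivery), and by low temperature with 2 in slight excess so that 3 is not arylated twice. It also needs methoxide to take C–F and not C–OAr: fluorine accelerates the rate-limiting addition far more than an aryloxy group does, and each methoxy group introduced deactivates the ring, so 4 should be inert to the small excess of NaOMe. Methoxide adds only reversibly to the formyl group, no hydroxide is present for a Cannizzaro reaction, and the mild acidic work-up returns the aldehyde.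

Step 2
Reactants: 4 2,6-dimethoxy-4-(2,4,6-trimethoxyphenoxy)benzaldehyde
Product: 6 2,6-dimethoxy-4-(2,4,6-trimethoxyphenoxy)phenol, via aryl formate 5 (not isolated)
Conditions: 30% H2O2 (1.3 equiv), cat. H2SO4, MeOH–CH2Cl2, 0 °C to rt; Na2S2O3 quench
Reagents that add atoms: hydrogen peroxide, OO
Why: Acid-catalysed Dakin oxidation (Baeyer–Villiger type): the peroxide adduct of the protonated aldehyde rearranges with migration of the very electron-rich aryl group to oxygen, and formate 5 is methanolysed in the same flask; a small excess of peroxide and a reductive quench protect the oxidisable phenol.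

Step 3
Reactants: 7 5-bromo-1,2,3-trimethoxybenzene
Product: 9 6-bromo-2,3,4-trimethoxybenzaldehyde, via chloro ether 8 (not isolated)
Conditions: Cl2CHOMe, TiCl4, CH2Cl2, −10 to 0 °C; then ice-water
Reagents that add atoms: dichloromethyl methyl ether, COC(Cl)Cl; water, O
Why: Rieche formylation; the two free positions of 7 are equivalent and each is ortho to one methoxy group and para to another, so a single aldehyde with the formyl group next to bromine should result, and the low temperature guards against cleavage of the methoxy group beside the carbonyl.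

Step 4
Reactants: 6 2,6-dimethoxy-4-(2,4,6-trimethoxyphenoxy)phenol; 9 6-bromo-2,3,4-trimethoxybenzaldehyde
Product: 10 2,3,4-trimethoxy-6-[2,6-dimethoxy-4-(2,4,6-trimethoxyphenoxy)phenoxy]benzaldehyde
Conditions: CuI (20 mol %), picolinic acid (40 mol %), K3PO4, DMSO, 90 °C, argon
Reagents that add atoms: none
Why: Ullmann diaryl ether synthesis under ligand-assisted copper catalysis, a system suited to di-ortho-substituted phenols; the ortho formyl group of 9 assists insertion of copper into the C–Br bond, and 6 has only one hydroxyl, so no selectivity question arises.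

Step 5
Reactants: 10 2,3,4-trimethoxy-6-[2,6-dimethoxy-4-(2,4,6-trimethoxyphenoxy)phenoxy]benzaldehyde
Product: 12 2,3,4-trimethoxy-6-[2,6-dimethoxy-4-(2,4,6-trimethoxyphenoxy)phenoxy]phenol, via aryl formate 11 (not isolated)
Conditions: 30% H2O2 (1.3 equiv), cat. H2SO4, MeOH–CH2Cl2, 0 °C to rt; Na2S2O3 quench
Reagents that add atoms: hydrogen peroxide, OO
Why: Acid-catalysed Dakin oxidation; the migrating ring C carries four oxygen substituents, two of them ortho and one para to the formyl carbon, so aryl migration should outrun hydride migration, and the only hydroxyl set free is the one at C6.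

Step 6
Reactants: 12 trimer phenol (as above); 2 2,4,6-trifluorobenzaldehyde
Product: 14 2,6-dimethoxy-4-{2,3,4-trimethoxy-6-[2,6-dimethoxy-4-(2,4,6-trimethoxyphenoxy)phenoxy]phenoxy}benzaldehyde, via difluoro aldehyde 13 (not isolated)
Conditions: 2 (1.1 equiv), K2CO3, DMF, 0 °C to rt; then NaOMe (2.2 equiv), MeOH, rt to 50 °C; aqueous NH4Cl work-up
Reagents that add atoms: sodium methoxide, [Na+].[O-]C
Why: The same three-component SNAr as in step 1; the C6 phenoxide of 12 is flanked by an aryloxy and a methoxy group and should therefore attack the unhindered para carbon of 2, after which methoxide replaces the two ortho fluorides of 13.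

Step 7
Reactants: 14 tetramer aldehyde (formyl at D4)
Product: 16 2,6-dimethoxy-4-{2,3,4-trimethoxy-6-[2,6-dimethoxy-4-(2,4,6-trimethoxyphenoxy)phenoxy]phenoxy}phenol, via aryl formate 15 (not isolated)
Conditions: 30% H2O2 (1.3 equiv), cat. H2SO4, MeOH–CH2Cl2, 0 °C to rt; Na2S2O3 quench
Reagents that add atoms: hydrogen peroxide, OO
Why: Acid-catalysed Dakin oxidation on a ring with the same substitution as in step 2, so the same aryl migration and in situ methanolysis of the formate are expected.

Step 8
Reactants: 16 tetramer phenol (hydroxyl at D4); 9 6-bromo-2,3,4-trimethoxybenzaldehyde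
Product: 17 pentamer aldehyde: 2,3,4-trimethoxy-6-(aryloxy)benzaldehyde whose aryloxy group is 16 bound through its D4 oxygen (formyl at E6, hydrogen at E2)
Conditions: CuI (20 mol %), picolinic acid (40 mol %), K3PO4, DMSO, 90 °C, argon
Reagents that add atoms: none
Why: Ullmann diaryl ether synthesis as in step 4; the reacting phenol has the same local environment as 6, and the ortho formyl group again assists the coupling.

Step 9
Reactants: 17 pentamer aldehyde (formyl at E6)
Product: 19 pentamer phenol: 2,3,4-trimethoxy-6-(aryloxy)phenol whose aryloxy group is 16 bound through its D4 oxygen (hydroxyl at E6), via aryl formate 18 (not isolated)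
Conditions: 30% H2O2 (1.3 equiv), cat. H2SO4, MeOH–CH2Cl2, 0 °C to rt; Na2S2O3 quench
Reagents that add atoms: hydrogen peroxide, OO
Why: Acid-catalysed Dakin oxidation as in step 5, on a ring E identical in substitution with ring C of 10.

Step 10
Reactants: 19 pentamer phenol (hydroxyl at E6); 2 2,4,6-trifluorobenzaldehyde
Product: 21 hexamer aldehyde: 2,6-dimethoxy-4-(aryloxy)benzaldehyde whose aryloxy group is 19 bound through its E6 oxygen (formyl at F4), via difluoro aldehyde 20 (not isolated)
Conditions: 2 (1.1 equiv), K2CO3, DMF, 0 °C to rt; then NaOMe (2.2 equiv), MeOH–THF, rt to 50 °C; aqueous NH4Cl work-up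
Reagents that add atoms: sodium methoxide, [Na+].[O-]C
Why: The three-component SNAr of step 1 repeated on the pentamer; para attack by the crowded E6 phenoxide, then two ortho substitutions by methoxide, with THF added for solubility.

Step 11
Reactants: 21 hexamer aldehyde (formyl at F4)
Product: 23 hexamer phenol: 2,6-dimethoxy-4-(aryloxy)phenol whose aryloxy group is 19 bound through its E6 oxygen (hydroxyl at F4), via aryl formate 22 (not isolated)
Conditions: 30% H2O2 (1.3 equiv), cat. H2SO4, MeOH–CH2Cl2, 0 °C to rt; Na2S2O3 quench
Reagents that add atoms: hydrogen peroxide, OO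
Why: Acid-catalysed Dakin oxidation as in steps 2 and 7.

Step 12
Reactants: 23 hexamer phenol (hydroxyl at F4); 2 2,4,6-trifluorobenzaldehyde
Product: 25 heptamer aldehyde: 2,6-dimethoxy-4-(aryloxy)benzaldehyde whose aryloxy group is 23 bound through its F4 oxygen (formyl at G4), via difluoro aldehyde 24 (not isolated)
Conditions: 2 (1.1 equiv), K2CO3, DMF, 0 °C to rt; then NaOMe (2.2 equiv), MeOH–THF, rt to 50 °C; aqueous NH4Cl work-up
Reagents that add atoms: sodium methoxide, [Na+].[O-]C
Why: The three-component SNAr once more; it completes the carbon–oxygen skeleton, with the formyl group standing for the G4 oxygen.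

Step 13
Reactants: 25 heptamer aldehyde (formyl at G4)
Product: 27 heptamer phenol: the heptadeca-O-methyl ether of the target with the G4 hydroxyl free, via aryl formate 26 (not isolated)
Conditions: 30% H2O2 (1.3 equiv), cat. H2SO4, MeOH–CH2Cl2, 0 °C to rt; Na2S2O3 quench
Reagents that add atoms: hydrogen peroxide, OO
Why: Acid-catalysed Dakin oxidation as before; all eighteen oxygens of the target are now in place, seventeen as methyl ethers and one as a free hydroxyl.

Step 14
Reactants: 27 heptamer phenol (seventeen methyl ethers)
Product: 28 CNP0292517.0, the octadecahydroxy heptamer A to G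
Conditions: BBr3 (excess), CH2Cl2, −78 °C to rt; then MeOH and degassed H2O, 0 °C, argon; reversed-phase chromatography with acidified, degassed eluents
Reagents that add atoms: none
Why: Lewis-acid ether cleavage: each methoxy oxygen binds boron and bromide attacks the methyl carbon by SN2, while the diaryl ethers offer no carbon open to such attack and should stay intact; hydrolysis of the boron aryloxides under acidic, oxygen-free conditions should release the polyphenol.

## Compound list

1 | 2,4,6-trimethoxyphenol | COc1cc(OC)c(O)c(OC)c1 | starting material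
2 | 2,4,6-trifluorobenzaldehyde | O=Cc1c(F)cc(F)cc1F | starting material
3 | 2,6-difluoro-4-(2,4,6-trimethoxyphenoxy)benzaldehyde (not isolated) | COc1cc(OC)c(Oc2cc(F)c(C=O)c(F)c2)c(OC)c1 | intermediate
4 | 2,6-dimethoxy-4-(2,4,6-trimethoxyphenoxy)benzaldehyde | COc1cc(OC)c(Oc2cc(OC)c(C=O)c(OC)c2)c(OC)c1 | intermediate
5 | 2,6-dimethoxy-4-(2,4,6-trimethoxyphenoxy)phenyl formate (not isolated) | COc1cc(OC)c(Oc2cc(OC)c(OC=O)c(OC)c2)c(OC)c1 | intermediate
6 | 2,6-dimethoxy-4-(2,4,6-trimethoxyphenoxy)phenol | COc1cc(OC)c(Oc2cc(OC)c(O)c(OC)c2)c(OC)c1 | intermediate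
7 | 5-bromo-1,2,3-trimethoxybenzene | COc1cc(Br)cc(OC)c1OC | starting material
8 | 1-bromo-2-[chloro(methoxy)methyl]-3,4,5-trimethoxybenzene, racemic (not isolated) | COC(Cl)c1c(Br)cc(OC)c(OC)c1OC | intermediate
9 | 6-bromo-2,3,4-trimethoxybenzaldehyde | O=Cc1c(Br)cc(OC)c(OC)c1OC | intermediate
10 | 2,3,4-trimethoxy-6-[2,6-dimethoxy-4-(2,4,6-trimethoxyphenoxy)phenoxy]benzaldehyde | COc1cc(OC)c(Oc2cc(OC)c(Oc3cc(OC)c(OC)c(OC)c3C=O)c(OC)c2)c(OC)c1 | intermediate
11 | formate of trimer phenol 12 (not isolated) | COc1cc(OC)c(Oc2cc(OC)c(Oc3cc(OC)c(OC)c(OC)c3OC=O)c(OC)c2)c(OC)c1 | intermediate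
12 | 2,3,4-trimethoxy-6-[2,6-dimethoxy-4-(2,4,6-trimethoxyphenoxy)phenoxy]phenol | COc1cc(OC)c(Oc2cc(OC)c(Oc3cc(OC)c(OC)c(OC)c3O)c(OC)c2)c(OC)c1 | intermediate
13 | tetramer 2,6-difluoro-4-(aryloxy)benzaldehyde, aryloxy = 12 through its C6 oxygen (not isolated) | COc1cc(OC)c(Oc2cc(OC)c(Oc3cc(OC)c(OC)c(OC)c3Oc4cc(F)c(C=O)c(F)c4)c(OC)c2)c(OC)c1 | intermediate
14 | tetramer aldehyde, 2,6-dimethoxy-4-(aryloxy)benzaldehyde, aryloxy = 12 through its C6 oxygen | COc1cc(OC)c(Oc2cc(OC)c(Oc3cc(OC)c(OC)c(OC)c3Oc4cc(OC)c(C=O)c(OC)c4)c(OC)c2)c(OC)c1 | intermediate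
15 | formate of tetramer phenol 16 (not isolated) | COc1cc(OC)c(Oc2cc(OC)c(Oc3cc(OC)c(OC)c(OC)c3Oc4cc(OC)c(OC=O)c(OC)c4)c(OC)c2)c(OC)c1 | intermediate
16 | tetramer phenol, 2,6-dimethoxy-4-(aryloxy)phenol, aryloxy = 12 through its C6 oxygen | COc1cc(OC)c(Oc2cc(OC)c(Oc3cc(OC)c(OC)c(OC)c3Oc4cc(OC)c(O)c(OC)c4)c(OC)c2)c(OC)c1 | intermediate
17 | pentamer aldehyde, 2,3,4-trimethoxy-6-(aryloxy)benzaldehyde, aryloxy = 16 through its D4 oxygen | COc1cc(OC)c(Oc2cc(OC)c(Oc3cc(OC)c(OC)c(OC)c3Oc4cc(OC)c(Oc5cc(OC)c(OC)c(OC)c5C=O)c(OC)c4)c(OC)c2)c(OC)c1 | intermediate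
18 | formate of pentamer phenol 19 (not isolated) | COc1cc(OC)c(Oc2cc(OC)c(Oc3cc(OC)c(OC)c(OC)c3Oc4cc(OC)c(Oc5cc(OC)c(OC)c(OC)c5OC=O)c(OC)c4)c(OC)c2)c(OC)c1 | intermediate
19 | pentamer phenol, 2,3,4-trimethoxy-6-(aryloxy)phenol, aryloxy = 16 through its D4 oxygen | COc1cc(OC)c(Oc2cc(OC)c(Oc3cc(OC)c(OC)c(OC)c3Oc4cc(OC)c(Oc5cc(OC)c(OC)c(OC)c5O)c(OC)c4)c(OC)c2)c(OC)c1 | intermediate
20 | hexamer 2,6-difluoro-4-(aryloxy)benzaldehyde, aryloxy = 19 through its E6 oxygen (not isolated) | COc1cc(OC)c(Oc2cc(OC)c(Oc3cc(OC)c(OC)c(OC)c3Oc4cc(OC)c(Oc5cc(OC)c(OC)c(OC)c5Oc6cc(F)c(C=O)c(F)c6)c(OC)c4)c(OC)c2)c(OC)c1 | intermediate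
21 | hexamer aldehyde, 2,6-dimethoxy-4-(aryloxy)benzaldehyde, aryloxy = 19 through its E6 oxygen | COc1cc(OC)c(Oc2cc(OC)c(Oc3cc(OC)c(OC)c(OC)c3Oc4cc(OC)c(Oc5cc(OC)c(OC)c(OC)c5Oc6cc(OC)c(C=O)c(OC)c6)c(OC)c4)c(OC)c2)c(OC)c1 | intermediate
22 | formate of hexamer phenol 23 (not isolated) | COc1cc(OC)c(Oc2cc(OC)c(Oc3cc(OC)c(OC)c(OC)c3Oc4cc(OC)c(Oc5cc(OC)c(OC)c(OC)c5Oc6cc(OC)c(OC=O)c(OC)c6)c(OC)c4)c(OC)c2)c(OC)c1 | intermediate
23 | hexamer phenol, 2,6-dimethoxy-4-(aryloxy)phenol, aryloxy = 19 through its E6 oxygen | COc1cc(OC)c(Oc2cc(OC)c(Oc3cc(OC)c(OC)c(OC)c3Oc4cc(OC)c(Oc5cc(OC)c(OC)c(OC)c5Oc6cc(OC)c(O)c(OC)c6)c(OC)c4)c(OC)c2)c(OC)c1 | intermediate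
24 | heptamer 2,6-difluoro-4-(aryloxy)benzaldehyde, aryloxy = 23 through its F4 oxygen (not isolated) | COc1cc(OC)c(Oc2cc(OC)c(Oc3cc(OC)c(OC)c(OC)c3Oc4cc(OC)c(Oc5cc(OC)c(OC)c(OC)c5Oc6cc(OC)c(Oc7cc(F)c(C=O)c(F)c7)c(OC)c6)c(OC)c4)c(OC)c2)c(OC)c1 | intermediate
25 | heptamer aldehyde, 2,6-dimethoxy-4-(aryloxy)benzaldehyde, aryloxy = 23 through its F4 oxygen | COc1cc(OC)c(Oc2cc(OC)c(Oc3cc(OC)c(OC)c(OC)c3Oc4cc(OC)c(Oc5cc(OC)c(OC)c(OC)c5Oc6cc(OC)c(Oc7cc(OC)c(C=O)c(OC)c7)c(OC)c6)c(OC)c4)c(OC)c2)c(OC)c1 | intermediate
26 | formate of heptamer phenol 27 (not isolated) | COc1cc(OC)c(Oc2cc(OC)c(Oc3cc(OC)c(OC)c(OC)c3Oc4cc(OC)c(Oc5cc(OC)c(OC)c(OC)c5Oc6cc(OC)c(Oc7cc(OC)c(OC=O)c(OC)c7)c(OC)c6)c(OC)c4)c(OC)c2)c(OC)c1 | intermediate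
27 | heptamer phenol, heptadeca-O-methyl ether of the target with free G4 hydroxyl | COc1cc(OC)c(Oc2cc(OC)c(Oc3cc(OC)c(OC)c(OC)c3Oc4cc(OC)c(Oc5cc(OC)c(OC)c(OC)c5Oc6cc(OC)c(Oc7cc(OC)c(O)c(OC)c7)c(OC)c6)c(OC)c4)c(OC)c2)c(OC)c1 | intermediate
28 | CNP0292517.0, octadecahydroxy heptamer A to G (achiral) | Oc1cc(O)c(Oc2cc(O)c(Oc3cc(O)c(O)c(O)c3Oc3cc(O)c(Oc4cc(O)c(O)c(O)c4Oc4cc(O)c(Oc5cc(O)c(O)c(O)c5)c(O)c4)c(O)c3)c(O)c2)c(O)c1 | target

## Step count and least certain steps

Total: 14 steps. Longest linear sequence: 13 steps (steps 1, 2 and 4 to 14, from 1 and 2); step 3 is a one-step side branch.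

**Step 1 (key step).** The most likely failure is loss of regiocontrol: attack of the phenoxide at an ortho fluoride, or a second arylation of 3. Slow displacement of the new aryloxy group by methoxide is a further risk, because that group is para to the formyl group. Fallback, from 1 back to 4: the two kinds of substitution are separated. Commercial 4-bromo-2,6-difluorobenzaldehyde (O=Cc1c(F)cc(Br)cc1F) is treated with NaOMe in MeOH to give 4-bromo-2,6-dimethoxybenzaldehyde F1. Compound 1 is then coupled with F1 under CuI, picolinic acid and K3PO4 in DMSO. The para formyl group activates the bromide, the ether position is fixed by the bromine, and the product is 4.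

**Step 4.** The crowded copper aryloxide may exchange slowly with the bromide, so that reduction of the C–Br bond of 9 and oxidative degradation of the electron-rich phenol take over. Fallback, from 6 back to 12, by addition–elimination on a quinone:
- Commercial 2,3-dimethoxyphenol (COc1cccc(O)c1OC) is oxidised with (KSO3)2NO to 2,3-dimethoxy-1,4-benzoquinone F2.
- Br2, then Et3N, gives 5-bromo-2,3-dimethoxy-1,4-benzoquinone F3.
- 6 and F3 with K2CO3 in MeCN at 0 °C should give the trimer aryloxyquinone F4. Because the quinone core is symmetric, direct and cine substitution lead to the same product.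
- Na2S2O4 reduces F4 to the trimer hydroquinone F5.
- One equivalent of MeI with K2CO3 in acetone should methylate the less hindered hydroxyl, the one next to the ring hydrogen, and give 12.

This detour depends on steric differentiation of two hydroxyls, which is why it is not the first choice.

**Step 8.** The same process risk as in step 4, on a larger and less soluble phenol. Fallback, from 16 back to 19: 16 and F3 (K2CO3, MeCN) give the pentamer aryloxyquinone F6. Na2S2O4 gives the pentamer hydroquinone F7. Selective methylation of the less hindered hydroxyl as above gives 19.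

**Step 13.** On the largest aldehyde, peroxide addition may become slow through poor solubility while the electron-rich phenol product is oxidised further. Fallback, from 23 to 28: ring G is introduced with its oxygen pattern complete. Copper-catalysed coupling of 23 with 7 (CuI, picolinic acid, K3PO4, DMSO, 110 °C) gives the permethylated heptamer F8, and BBr3 as in step 14 gives 28. This coupling uses an unactivated bromide and is for that reason held in reserve.

**Step 14.** Cleavage may stay incomplete across seventeen sites, and the free polyphenol may be oxidised during isolation. Fallback, from 27 to 28: the crude product of the BBr3 reaction is acetylated at once (Ac2O, pyridine) to the octadecaacetate F9, which is stable and can be purified on silica. It is then deacetylated with HCl in degassed MeOH at 40 °C under argon to give 28.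

## Further compounds

F1 | step 1 | 4-bromo-2,6-dimethoxybenzaldehyde | COc1cc(Br)cc(OC)c1C=O
F2 | step 4 | 2,3-dimethoxy-1,4-benzoquinone | COC1=C(OC)C(=O)C=CC1=O
F3 | step 4 | 5-bromo-2,3-dimethoxy-1,4-benzoquinone | COC1=C(OC)C(=O)C(Br)=CC1=O
F4 | step 4 | 5-[2,6-dimethoxy-4-(2,4,6-trimethoxyphenoxy)phenoxy]-2,3-dimethoxy-1,4-benzoquinone | COC8=C(OC)C(=O)C(Oc2c(OC)cc(Oc1c(OC)cc(OC)cc1OC)cc2OC)=CC8=O
F5 | step 4 | 5-[2,6-dimethoxy-4-(2,4,6-trimethoxyphenoxy)phenoxy]-2,3-dimethoxybenzene-1,4-diol | COc1cc(OC)c(Oc2cc(OC)c(Oc3cc(O)c(OC)c(OC)c3O)c(OC)c2)c(OC)c1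
F6 | step 8 | pentamer quinone, 5-(aryloxy)-2,3-dimethoxy-1,4-benzoquinone, aryloxy = 16 through its D4 oxygen | COC8=C(OC)C(=O)C(Oc4c(OC)cc(Oc3c(OC)c(OC)c(OC)cc3Oc2c(OC)cc(Oc1c(OC)cc(OC)cc1OC)cc2OC)cc4OC)=CC8=O
F7 | step 8 | pentamer hydroquinone, 5-(aryloxy)-2,3-dimethoxybenzene-1,4-diol, aryloxy = 16 through its D4 oxygen | COc1cc(OC)c(Oc2cc(OC)c(Oc3cc(OC)c(OC)c(OC)c3Oc4cc(OC)c(Oc5cc(O)c(OC)c(OC)c5O)c(OC)c4)c(OC)c2)c(OC)c1
F8 | step 13 | permethylated heptamer, octadeca-O-methyl ether of the target | COc1cc(OC)c(Oc2cc(OC)c(Oc3cc(OC)c(OC)c(OC)c3Oc4cc(OC)c(Oc5cc(OC)c(OC)c(OC)c5Oc6cc(OC)c(Oc7cc(OC)c(OC)c(OC)c7)c(OC)c6)c(OC)c4)c(OC)c2)c(OC)c1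
F9 | step 14 | octadecaacetate of the target | CC(=O)Oc1cc(OC(C)=O)c(Oc2cc(OC(C)=O)c(Oc3cc(OC(C)=O)c(OC(C)=O)c(OC(C)=O)c3Oc3cc(OC(C)=O)c(Oc4cc(OC(C)=O)c(OC(C)=O)c(OC(C)=O)c4Oc4cc(OC(C)=O)c(Oc5cc(OC(C)=O)c(OC(C)=O)c(OC(C)=O)c5)c(OC(C)=O)c4)c(OC(C)=O)c3)c(OC(C)=O)c2)c(OC(C)=O)c1
A1 | alternative 1 | hexamer phenol, rings B to G, hydroxyl at B1, all other oxygens methylated | Oc2cc(OC)c(Oc3cc(OC)c(OC)c(OC)c3Oc3cc(OC)c(Oc4cc(OC)c(OC)c(OC)c4Oc4cc(OC)c(Oc5cc(OC)c(OC)c(OC)c5)c(OC)c4)c(OC)c3)c(OC)c2
A2 | alternative 1 | dimethyl 2-(aryloxy)-3,5-dioxoheptanedioate, racemic, aryloxy = A1 through its B1 oxygen | COC(=O)CC(=O)CC(=O)C(Oc2cc(OC)c(Oc3cc(OC)c(OC)c(OC)c3Oc3cc(OC)c(Oc4cc(OC)c(OC)c(OC)c4Oc4cc(OC)c(Oc5cc(OC)c(OC)c(OC)c5)c(OC)c4)c(OC)c3)c(OC)c2)C(=O)OC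
A3 | alternative 1 | heptamer with ring A as methyl 2,4,6-trihydroxy-3-(aryloxy)benzoate | COC(=O)c1c(O)cc(O)c(Oc2cc(OC)c(Oc3cc(OC)c(OC)c(OC)c3Oc3cc(OC)c(Oc4cc(OC)c(OC)c(OC)c4Oc4cc(OC)c(Oc5cc(OC)c(OC)c(OC)c5)c(OC)c4)c(OC)c3)c(OC)c2)c1O
A4 | alternative 2 | dimethyl squarate | COC1=C(OC)C(=O)C1=O
A5 | alternative 2 | 4-hydroxy-4-(aryloxyethynyl)-2,3-dimethoxycyclobut-2-en-1-one, racemic, aryloxy = 16 through its D4 oxygen | COC8=C(OC)C(O)(C#COc4c(OC)cc(Oc3c(OC)c(OC)c(OC)cc3Oc2c(OC)cc(Oc1c(OC)cc(OC)cc1OC)cc2OC)cc4OC)C8=O
A6 | alternative 2 | pentamer with ring E as 5-(aryloxy)-2,3-dimethoxy-1,4-benzoquinone | COC8=C(OC)C(=O)C(Oc4c(OC)cc(Oc3c(OC)c(OC)c(OC)cc3Oc2c(OC)cc(Oc1c(OC)cc(OC)cc1OC)cc2OC)cc4OC)=CC8=O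
A7 | alternative 3 | dimethyl (E)-3-(aryloxy)pent-2-enedioate, aryloxy = 12 through its C6 oxygen | COC(=O)C/C(=C\C(=O)OC)Oc3c(OC)c(OC)c(OC)cc3Oc2c(OC)cc(Oc1c(OC)cc(OC)cc1OC)cc2OC
A8 | alternative 3 | 2-(aryloxy)malonyl dichloride, aryloxy = trimer of rings E, F and G through its E1 oxygen | O=C(Cl)C(C(=O)Cl)Oc4cc(OC)c(OC)c(OC)c4Oc5cc(OC)c(Oc6cc(OC)c(OC)c(OC)c6)c(OC)c5
A9 | alternative 3 | heptamer with ring D as dimethyl 4,6-dihydroxy-2,5-bis(aryloxy)isophthalate | COC(=O)c7c(O)c(Oc4cc(OC)c(OC)c(OC)c4Oc5cc(OC)c(Oc6cc(OC)c(OC)c(OC)c6)c(OC)c5)c(O)c(C(=O)OC)c7Oc3c(OC)c(OC)c(OC)cc3Oc2c(OC)cc(Oc1c(OC)cc(OC)cc1OC)cc2OC
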